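**Retrosynthetic overview**

1. Ring C (pyranone, formed last): target 26 ⇐ acid cyclodehydration of β-diketone 25 ⇐ intermolecular Claisen condensation of the o-hydroxyacetophenone 22 (as its lithium polyanion) with benzoyl chloride 23.
2. 22 ⇐ aryl bromide 18 by Stille acetylation with 19 and hydrogenolysis of two benzyl ethers; the bromine is placed ortho to a chelated phenol at the aldehyde stage, which fixes the substitution pattern of ring A.
3. Piperidine ring (formed first): 18 ⇐ N-methyl lactam 17 ⇐ δ-amino ester 14 ⇐ β-amino ester 10 by a two-carbon Wittig homologation.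
4. Key C–C bond and the only stereocentre: 10 ⇐ Mannich addition of the titanium enolate of methyl acetate 7 to the (R)-tert-butanesulfinyl imine 6, which creates piperidine C2–C3 and sets C2 as S.
5. 6 ⇐ 2,4,6-trihydroxybenzaldehyde 1 (benzylation, bromination, methylation) and (R)-tert-butanesulfinamide 5.

Assumption: the stereocentre in the target SMILES is read as (S) at C2 of the piperidine; the enantiomeric purity should be checked by chiral HPLC after steps 9 and 15.

**Route**

Step 1
Reactants: 1 2,4,6-trihydroxybenzaldehyde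
Product: 2 2,4-bis(benzyloxy)-6-hydroxybenzaldehyde
Conditions: BnBr (2.05 equiv), K2CO3 (2.2 equiv), DMF, 0 °C → rt
Reagents that add atoms: benzyl bromide, BrCc1ccccc1
Why: Williamson etherification alkylates the two more acidic, non-chelated phenols, while the phenol hydrogen-bonded to the formyl group stays free under K2CO3 at rt.

Step 2
Reactants: 2 2,4-bis(benzyloxy)-6-hydroxybenzaldehyde
Product: 3 4,6-bis(benzyloxy)-3-bromo-2-hydroxybenzaldehyde
Conditions: N-bromosuccinimide (1.02 equiv), MeCN–CH2Cl2, −10 → 0 °C, dark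
Reagents that add atoms: N-bromosuccinimide, O=C1CCC(=O)N1Br
Why: Electrophilic aromatic bromination goes ortho to the chelated phenol (C3) rather than to C5, which is flanked by two benzyloxy groups; the site is confirmed by NOE from the remaining aryl H to both OCH2Ph groups.

Step 3
Reactants: 3 4,6-bis(benzyloxy)-3-bromo-2-hydroxybenzaldehyde
Product: 4 4,6-bis(benzyloxy)-3-bromo-2-methoxybenzaldehyde
Conditions: MeI (3 equiv), K2CO3 (2 equiv), DMF, 40 °C
Reagents that add atoms: iodomethane, CI
Why: Williamson methylation of the remaining chelated phenol with excess MeI in DMF installs the methoxy group that becomes the 5-OMe of the flavone.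

Step 4
Reactants: 4 4,6-bis(benzyloxy)-3-bromo-2-methoxybenzaldehyde; 5 (R)-2-methylpropane-2-sulfinamide
Product: 6 (R,E)-N-[4,6-bis(benzyloxy)-3-bromo-2-methoxybenzylidene]-2-methylpropane-2-sulfinamide
Conditions: Ti(OEt)4 (2.5 equiv), THF, 65 °C
Reagents that add atoms: none
Why: Ti(OEt)4-mediated condensation (Ellman imine formation) activates the hindered aldehyde and scavenges water, giving the E-sulfinyl imine without touching the sulfur stereocentre.

Step 5
Reactants: 6 (R,E)-N-[4,6-bis(benzyloxy)-3-bromo-2-methoxybenzylidene]-2-methylpropane-2-sulfinamide; 7 methyl acetate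
Product: 10 methyl (3S)-3-[4,6-bis(benzyloxy)-3-bromo-2-methoxyphenyl]-3-{[(R)-tert-butylsulfinyl]amino}propanoate, via lithium enolate 8 (not isolated), via titanium enolate 9 (not isolated)
Conditions: LiN(iPr)2 (3 equiv), THF, −78 °C; ClTi(OiPr)3 (6 equiv), −78 °C; then 6, −78 °C, 4 h; aq. NH4Cl
Reagents that add atoms: none
Why: Intermolecular Mannich addition through a closed six-membered chair, with titanium bridging the enolate and sulfinyl oxygens and the tert-butyl group pseudo-equatorial, delivers the enolate to the Si face of the (R)-sulfinyl E-imine and sets the new centre as 3S.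

Step 6
Reactants: 10 methyl (3S)-3-[4,6-bis(benzyloxy)-3-bromo-2-methoxyphenyl]-3-{[(R)-tert-butylsulfinyl]amino}propanoate
Product: 11 (R)-N-[(1S)-1-[4,6-bis(benzyloxy)-3-bromo-2-methoxyphenyl]-3-oxopropyl]-2-methylpropane-2-sulfinamide
Conditions: iBu2AlH (2.2 equiv), CH2Cl2, −78 °C; MeOH, then aq. KNaC4H4O6
Reagents that add atoms: none
Why: Partial ester reduction with iBu2AlH at −78 °C stops at the aldehyde because the aluminium hemiacetal is stabilised by chelation to the sulfinamide nitrogen until work-up.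

Step 7
Reactants: 11 (R)-N-[(1S)-1-[4,6-bis(benzyloxy)-3-bromo-2-methoxyphenyl]-3-oxopropyl]-2-methylpropane-2-sulfinamide; 12 methyl (triphenylphosphoranylidene)acetate
Product: 13 methyl (2E,5S)-5-[4,6-bis(benzyloxy)-3-bromo-2-methoxyphenyl]-5-{[(R)-tert-butylsulfinyl]amino}pent-2-enoate
Conditions: CH2Cl2, rt → 40 °C
Reagents that add atoms: none
Why: Wittig olefination with a stabilised, weakly basic ylide adds the last two ring carbons E-selectively without β-elimination or epimerisation of the amino aldehyde.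

Step 8
Reactants: 13 methyl (2E,5S)-5-[4,6-bis(benzyloxy)-3-bromo-2-methoxyphenyl]-5-{[(R)-tert-butylsulfinyl]amino}pent-2-enoate
Product: 14 methyl (5S)-5-[4,6-bis(benzyloxy)-3-bromo-2-methoxyphenyl]-5-{[(R)-tert-butylsulfinyl]amino}pentanoate
Conditions: Cu(OAc)2·H2O (5 mol %), 1,2-bis(diphenylphosphino)benzene (5 mol %), (EtO)2MeSiH (3 equiv), t-BuOH (3 equiv), toluene, rt
Reagents that add atoms: none
Why: Conjugate (1,4-) reduction by a phosphine-ligated monovalent copper hydride saturates only the enoate and leaves the aryl bromide, benzyl ethers and sulfinamide untouched, which Pd/C hydrogenation would not.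

Step 9
Reactants: 14 methyl (5S)-5-[4,6-bis(benzyloxy)-3-bromo-2-methoxyphenyl]-5-{[(R)-tert-butylsulfinyl]amino}pentanoate
Product: 16 (6S)-6-[4,6-bis(benzyloxy)-3-bromo-2-methoxyphenyl]piperidin-2-one, via amino ester 15 (not isolated)
Conditions: HCl (4 M in dioxane, 3 equiv), MeOH, 0 °C, 30 min; then K2CO3 (5 equiv), MeOH, 50 °C
Reagents that add atoms: none
Why: Acidic methanolysis of the S–N bond at 0 °C (cold and brief to avoid benzylic ionisation) frees the amine, which on neutralisation closes the six-membered lactam by intramolecular aminolysis without touching the stereocentre.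

Step 10
Reactants: 16 (6S)-6-[4,6-bis(benzyloxy)-3-bromo-2-methoxyphenyl]piperidin-2-one
Product: 17 (6S)-6-[4,6-bis(benzyloxy)-3-bromo-2-methoxyphenyl]-1-methylpiperidin-2-one
Conditions: NaH (1.3 equiv), MeI (1.5 equiv), THF–DMF, 0 °C → rt
Reagents that add atoms: iodomethane, CI
Why: N-alkylation of the lactam sodium salt installs the N-methyl group while nitrogen is still non-basic, so no quaternisation can occur and no N-protecting group is needed later.

Step 11
Reactants: 17 (6S)-6-[4,6-bis(benzyloxy)-3-bromo-2-methoxyphenyl]-1-methylpiperidin-2-one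
Product: 18 (2S)-2-[4,6-bis(benzyloxy)-3-bromo-2-methoxyphenyl]-1-methylpiperidine
Conditions: AlH3 (made in the flask from LiAlH4 and AlCl3, 3:1), THF, 0 °C → rt; Na2SO4·10H2O quench
Reagents that add atoms: none
Why: Alane reduction of the tertiary lactam proceeds through the iminium ion to the amine at or below rt and does not reduce the aryl bromide.

Step 12
Reactants: 18 (2S)-2-[4,6-bis(benzyloxy)-3-bromo-2-methoxyphenyl]-1-methylpiperidine; 19 tributyl(1-ethoxyethenyl)stannane
Product: 21 1-{4,6-bis(benzyloxy)-2-methoxy-3-[(2S)-1-methylpiperidin-2-yl]phenyl}ethan-1-one, via enol ether 20 (not isolated)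
Conditions: Pd2(dba)3 (5 mol %), P(t-Bu)3 (12 mol %), CsF (2.2 equiv), dioxane, 100 °C; then 1 M aq. HCl, THF, rt; NaHCO3
Reagents that add atoms: water, O
Why: Stille cross-coupling, with the bulky electron-rich phosphine enabling oxidative addition of the hindered electron-rich bromide to zerovalent palladium and fluoride activating the stannane, gives an enol ether that mild acid hydrolyses to the methyl ketone exactly at the former bromine position.

Step 13
Reactants: 21 1-{4,6-bis(benzyloxy)-2-methoxy-3-[(2S)-1-methylpiperidin-2-yl]phenyl}ethan-1-one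
Product: 22 1-{4,6-dihydroxy-2-methoxy-3-[(2S)-1-methylpiperidin-2-yl]phenyl}ethan-1-one
Conditions: H2 (1 atm), 10% Pd/C, MeOH–EtOAc, rt
Reagents that add atoms: none
Why: Catalytic hydrogenolysis removes both benzyl ethers, while the chelated electron-rich aryl ketone and the ring C–N bond of the hindered 2-arylpiperidine are inert at 1 atm and rt.

Step 14
Reactants: 22 1-{4,6-dihydroxy-2-methoxy-3-[(2S)-1-methylpiperidin-2-yl]phenyl}ethan-1-one; 23 benzoyl chloride
Product: 25 1-{4,6-dihydroxy-2-methoxy-3-[(2S)-1-methylpiperidin-2-yl]phenyl}-3-phenylpropane-1,3-dione, via trilithium polyanion 24 (not isolated)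
Conditions: LiN(SiMe3)2 (5 equiv), THF, −78 → −10 °C; 23 (1.05 equiv), −78 °C → rt; aq. NH4Cl
Reagents that add atoms: none
Why: Intermolecular Claisen condensation, in which the ketone enolate carbon is the most nucleophilic site of the lithium polyanion and is C-acylated by one equivalent of benzoyl chloride, gives the β-diketone directly; the benzylic C–H next to the tertiary amine is not acidic, so the stereocentre is safe.

Step 15
Reactants: 25 1-{4,6-dihydroxy-2-methoxy-3-[(2S)-1-methylpiperidin-2-yl]phenyl}-3-phenylpropane-1,3-dione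
Product: 26 7-hydroxy-5-methoxy-6-[(2S)-1-methylpiperidin-2-yl]-2-phenyl-4H-chromen-4-one
Conditions: CF3CO2H–CH2Cl2 (1:2), 0 °C → rt (40 °C if slow); aq. NaHCO3 to pH 8
Reagents that add atoms: none
Why: Acid-catalysed cyclodehydration (hemiketal formation by the only phenol ortho to the ketone, then loss of water) closes ring C with a single possible regiochemistry, and keeping the amine protonated at or near rt avoids retro-Mannich racemisation.

**Compound list**

1 | 2,4,6-trihydroxybenzaldehyde | O=Cc1c(O)cc(O)cc1O | starting material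
2 | 2,4-bis(benzyloxy)-6-hydroxybenzaldehyde | O=Cc1c(O)cc(OCc2ccccc2)cc1OCc1ccccc1 | intermediate
3 | 4,6-bis(benzyloxy)-3-bromo-2-hydroxybenzaldehyde | O=Cc1c(O)c(Br)c(OCc2ccccc2)cc1OCc1ccccc1 | intermediate
4 | 4,6-bis(benzyloxy)-3-bromo-2-methoxybenzaldehyde | O=Cc1c(OC)c(Br)c(OCc2ccccc2)cc1OCc1ccccc1 | intermediate
5 | (R)-2-methylpropane-2-sulfinamide | CC(C)(C)[S@@](=O)N | starting material
6 | (R,E)-N-[4,6-bis(benzyloxy)-3-bromo-2-methoxybenzylidene]-2-methylpropane-2-sulfinamide | CC(C)(C)[S@@](=O)/N=C/c1c(OC)c(Br)c(OCc2ccccc2)cc1OCc1ccccc1 | intermediate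
7 | methyl acetate | COC(C)=O | starting material
8 | lithium enolate of methyl acetate (lithium 1-methoxyethenolate) | [Li+].[O-]C(=C)OC | intermediate
9 | triisopropoxytitanium enolate of methyl acetate | C=C(OC)O[Ti](OC(C)C)(OC(C)C)OC(C)C | intermediate
10 | methyl (3S)-3-[4,6-bis(benzyloxy)-3-bromo-2-methoxyphenyl]-3-{[(R)-tert-butylsulfinyl]amino}propanoate | CC(C)(C)[S@@](=O)N[C@@H](CC(=O)OC)c1c(OC)c(Br)c(OCc2ccccc2)cc1OCc1ccccc1 | intermediate
11 | (R)-N-[(1S)-1-[4,6-bis(benzyloxy)-3-bromo-2-methoxyphenyl]-3-oxopropyl]-2-methylpropane-2-sulfinamide | CC(C)(C)[S@@](=O)N[C@@H](CC=O)c1c(OC)c(Br)c(OCc2ccccc2)cc1OCc1ccccc1 | intermediate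
12 | methyl (triphenylphosphoranylidene)acetate | COC(=O)C=P(c1ccccc1)(c1ccccc1)c1ccccc1 | starting material
13 | methyl (2E,5S)-5-[4,6-bis(benzyloxy)-3-bromo-2-methoxyphenyl]-5-{[(R)-tert-butylsulfinyl]amino}pent-2-enoate | CC(C)(C)[S@@](=O)N[C@@H](C/C=C/C(=O)OC)c1c(OC)c(Br)c(OCc2ccccc2)cc1OCc1ccccc1 | intermediate
14 | methyl (5S)-5-[4,6-bis(benzyloxy)-3-bromo-2-methoxyphenyl]-5-{[(R)-tert-butylsulfinyl]amino}pentanoate | CC(C)(C)[S@@](=O)N[C@@H](CCCC(=O)OC)c1c(OC)c(Br)c(OCc2ccccc2)cc1OCc1ccccc1 | intermediate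
15 | methyl (5S)-5-amino-5-[4,6-bis(benzyloxy)-3-bromo-2-methoxyphenyl]pentanoate (hydrochloride in the flask) | COC(=O)CCC[C@H](N)c1c(OC)c(Br)c(OCc2ccccc2)cc1OCc1ccccc1 | intermediate
16 | (6S)-6-[4,6-bis(benzyloxy)-3-bromo-2-methoxyphenyl]piperidin-2-one | O=C1CCC[C@H](N1)c1c(OC)c(Br)c(OCc2ccccc2)cc1OCc1ccccc1 | intermediate
17 | (6S)-6-[4,6-bis(benzyloxy)-3-bromo-2-methoxyphenyl]-1-methylpiperidin-2-one | CN1C(=O)CCC[C@H]1c1c(OC)c(Br)c(OCc2ccccc2)cc1OCc1ccccc1 | intermediate
18 | (2S)-2-[4,6-bis(benzyloxy)-3-bromo-2-methoxyphenyl]-1-methylpiperidine | CN1CCCC[C@H]1c1c(OC)c(Br)c(OCc2ccccc2)cc1OCc1ccccc1 | intermediate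
19 | tributyl(1-ethoxyethenyl)stannane | CCCC[Sn](CCCC)(CCCC)C(=C)OCC | starting material
20 | (2S)-2-[4,6-bis(benzyloxy)-3-(1-ethoxyethenyl)-2-methoxyphenyl]-1-methylpiperidine | CCOC(=C)c1c(OC)c([C@@H]2CCCCN2C)c(OCc2ccccc2)cc1OCc1ccccc1 | intermediate
21 | 1-{4,6-bis(benzyloxy)-2-methoxy-3-[(2S)-1-methylpiperidin-2-yl]phenyl}ethan-1-one | CC(=O)c1c(OC)c([C@@H]2CCCCN2C)c(OCc2ccccc2)cc1OCc1ccccc1 | intermediate
22 | 1-{4,6-dihydroxy-2-methoxy-3-[(2S)-1-methylpiperidin-2-yl]phenyl}ethan-1-one | CC(=O)c1c(OC)c([C@@H]2CCCCN2C)c(O)cc1O | intermediate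
23 | benzoyl chloride | O=C(Cl)c1ccccc1 | starting material
24 | trilithium salt of 22 (bis-phenoxide enolate) | [Li+].[Li+].[Li+].C=C([O-])c1c(OC)c([C@@H]2CCCCN2C)c([O-])cc1[O-] | intermediate
25 | 1-{4,6-dihydroxy-2-methoxy-3-[(2S)-1-methylpiperidin-2-yl]phenyl}-3-phenylpropane-1,3-dione | O=C(CC(=O)c1ccccc1)c1c(OC)c([C@@H]2CCCCN2C)c(O)cc1O | intermediate
26 | 7-hydroxy-5-methoxy-6-[(2S)-1-methylpiperidin-2-yl]-2-phenyl-4H-chromen-4-one | COc1c([C@@H]2CCCCN2C)c(O)cc2oc(-c3ccccc3)cc(=O)c12 | target

**Totals and risks**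

Total step count: 15. Longest linear sequence: 15 steps (1 → 26); all other inputs are commercial.

The three steps most likely to fail:

First, step 5: the imine 6 is di-ortho-substituted and electron-rich, so the Mannich addition may be slow or give a poor diastereomer ratio. The fallback sets out from 6. Indium powder and allyl bromide in THF at 60 °C add an allyl group to the same Si face through a chelated chair. This gives the homoallylic sulfinamide (R)-N-[(1S)-1-[4,6-bis(benzyloxy)-3-bromo-2-methoxyphenyl]but-3-en-1-yl]-2-methylpropane-2-sulfinamide F1. Cross-metathesis of F1 with methyl acrylate (second-generation Hoveyda–Grubbs catalyst, CH2Cl2, 40 °C) then gives the enoate directly, so the route is rejoined at 13 and steps 5 to 7 are bypassed.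

Second, step 12: the bromide is flanked by two alkoxy groups, so the Stille coupling may stall. The fallback sets out from 18. Bromine–lithium exchange (n-BuLi, THF, −78 °C; no acidic benzylic C–H next to the tertiary amine) followed by acetaldehyde gives the benzylic alcohol 1-{4,6-bis(benzyloxy)-2-methoxy-3-[(2S)-1-methylpiperidin-2-yl]phenyl}ethan-1-ol F2 as a mixture of carbinol epimers. Swern oxidation (oxalyl chloride, DMSO, Et3N, −78 °C) then comes back to the route at 21.

Third, step 14: O-benzoylation of the phenoxides may compete with C-acylation of the polyanion. The fallback sets out from 22. Benzoyl chloride (2.5 equiv) in pyridine gives the bis-ester 4-acetyl-5-methoxy-6-[(2S)-1-methylpiperidin-2-yl]-1,3-phenylene dibenzoate F3. Powdered KOH in pyridine at 50 °C effects the intramolecular Baker–Venkataraman acyl shift to 5-hydroxy-3-methoxy-2-[(2S)-1-methylpiperidin-2-yl]-4-(3-oxo-3-phenylpropanoyl)phenyl benzoate F4. K2CO3 in MeOH removes the remaining benzoate, and the route is rejoined at 25.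

**Further compounds**

F1 | step 5 | (R)-N-[(1S)-1-[4,6-bis(benzyloxy)-3-bromo-2-methoxyphenyl]but-3-en-1-yl]-2-methylpropane-2-sulfinamide | CC(C)(C)[S@@](=O)N[C@@H](CC=C)c1c(OC)c(Br)c(OCc2ccccc2)cc1OCc1ccccc1
F2 | step 12 | 1-{4,6-bis(benzyloxy)-2-methoxy-3-[(2S)-1-methylpiperidin-2-yl]phenyl}ethan-1-ol (carbinol epimers) | CC(O)c1c(OC)c([C@@H]2CCCCN2C)c(OCc2ccccc2)cc1OCc1ccccc1
F3 | step 14 | 4-acetyl-5-methoxy-6-[(2S)-1-methylpiperidin-2-yl]-1,3-phenylene dibenzoate | CC(=O)c1c(OC)c([C@@H]2CCCCN2C)c(OC(=O)c2ccccc2)cc1OC(=O)c1ccccc1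
F4 | step 14 | 5-hydroxy-3-methoxy-2-[(2S)-1-methylpiperidin-2-yl]-4-(3-oxo-3-phenylpropanoyl)phenyl benzoate | O=C(CC(=O)c1ccccc1)c1c(OC)c([C@@H]2CCCCN2C)c(OC(=O)c2ccccc2)cc1O
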